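The route rests on disconnecting the cyclohexene ring between its C10 methylene and the oxygenated carbon C9 (spiro[4.5]decane numbering, C5 spiro). C10 lies between quaternary C5 and C9, so a temporary tert-butoxycarbonyl group on C10 and C9 at the ester level turn this bond into a Dieckmann bond. The precursor is a cyclopentane carrying CH2CO2t-Bu and a (Z)-configured CH=CH–CH(CH3)CO2Me arm on one carbon; one base-mediated step closes the six-membered ring as a β-keto ester, which is then decarboxylated to the 2-methylenone. The cyclopentane, its three ring stereocentres and the side-chain methine are mapped onto (4aS,7S,7aR)-nepetalactone, whose lactone enolate sets the spiro centre.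

Key step: step 7

Assumption: (4aS,7S,7aR)-nepetalactone, the main constituent of catnip oil, is taken as a purchasable starting material; core atoms are numbered as in spiro[4.5]decane (C1 = CH–CH3, C4 = CH bearing the side chain, C5 = spiro carbon, C6 = CH2, C7=C8(CH3), C9 = C–O, C10 = CH2).

Step 1
Reactants: 1 (4aS,7S,7aR)-nepetalactone
Product: 2 (4S,4aR,7S,7aR)-dihydronepetalactone
Conditions: H2 (3 atm), Pd/C, EtOAc, rt
Reagents that add atoms: none
Why: Catalytic hydrogenation should add H2 to the enol-lactone alkene from the convex face of the cis-fused bicycle (the face of H-4a and H-7a), which sets the 4S methine that becomes the side-chain stereocentre, while C4a, C7 and C7a are carried over from the terpene.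

Step 2
Reactants: 2 dihydronepetalactone; 3 tert-butyl bromoacetate
Product: 4 7a-(tert-butoxycarbonylmethyl) lactone
Conditions: LiN(i-Pr)2, THF, −78 °C; then 3, DMPU, −78 to −20 °C
Reagents that add atoms: none
Why: Lactone enolate alkylation (SN2 on the bromoacetate): the electrophile should enter axially on the enolate face anti to the C4a–C4 bond so that the bicycle stays cis-fused, which places the new CH2 on the side of H-4a and of the C7 methyl and thereby sets the quaternary (future spiro) centre in the configuration of the target.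

Step 3
Reactants: 4 alkylated lactone
Product: 5 lactol
Conditions: i-Bu2AlH (1.1 equiv), CH2Cl2, −78 °C
Reagents that add atoms: none
Why: Partial reduction of a lactone to its lactol with i-Bu2AlH at low temperature (the tetrahedral aluminate persists until work-up), the bulky tert-butyl ester being reduced far more slowly.

Step 4
Reactants: 6 triphenylphosphine; 7 3-bromo-2-methylpropanoic acid
Product: 8 (2-carboxypropyl)triphenylphosphonium bromide
Conditions: MeCN, reflux
Reagents that add atoms: none
Why: Quaternisation of PPh3 by the primary bromide (SN2; any elimination to methacrylic acid is followed by conjugate addition of Ph3P·HBr to the same salt).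

Step 5
Reactants: 5 lactol; 8 phosphonium salt
Product: 9 (Z)-hydroxy acid
Conditions: 8 (2.5 equiv), NaN(SiMe3)2 (5 equiv), THF, 0 °C; then 5, 0 to 40 °C; aqueous citric acid
Reagents that add atoms: none
Why: Wittig olefination of the lactol, which reacts through its open hydroxy aldehyde, with the non-stabilised ylide (carboxyl masked as its salt) should give the (Z)-alkene; the methine next to the carboxyl is formed as a mixture that is erased in step 8.

Step 6
Reactants: 9 hydroxy acid
Product: 10 hydroxy methyl ester
Conditions: MeI, KHCO3, DMF, rt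
Reagents that add atoms: iodomethane, CI
Why: SN2 O-methylation of the carboxylate under bicarbonate, which leaves the primary alcohol and the tert-butyl ester untouched.

Step 7
Reactants: 10 hydroxy diester
Product: 11 spirocyclic β-keto tert-butyl ester
Conditions: KOt-Bu (3.5 equiv), THF (0.02 M), 0 °C to rt; AcOH quench
Reagents that add atoms: none
Why: KOt-Bu equilibrates the ester enolates; the enolate of the tert-butyl acetate arm (C10, made nucleophilic by its temporary ester) adds to the methyl ester carbonyl (C9) and expels methoxide, a Dieckmann condensation (intramolecular Claisen condensation) that forms the C9–C10 bond. The cyclohexene ring closes in the 6-exo-trig mode (enolate C=C outside the ring), the cis ring alkene holding the two arms on the same side. No lasting stereocentre is created: C10 and C8 of 11 are mixtures that become CH2 and sp2 in step 8, and the spiro centre set in step 2 is not touched. The selectivity needed is between the two Claisen directions: only the wanted closure ends in a doubly stabilised β-keto ester enolate and is therefore the thermodynamic sink, whereas attack of the methyl-ester dienolate on the hindered tert-butyl ester is slow and would give a non-enolisable, reversibly formed product. Alkene migration and E/Z scrambling through the dienolate do no harm, because the isomers interconvert and only the cyclisable ones are drained, and high dilution suppresses intermolecular acyl transfer by the side-chain alkoxide.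

Step 8
Reactants: 11 β-keto ester
Product: 12 hydroxy enone
Conditions: p-TsOH·H2O (0.3 equiv), toluene, 90 °C
Reagents that add atoms: none
Why: Acid-catalysed loss of isobutene from the tert-butyl ester, decarboxylation of the resulting β-keto acid and acid-catalysed migration of the β,γ-alkene into conjugation should converge all isomers of 11 on the 2-methylcyclohex-2-enone; no stereocentre is formed.

Step 9
Reactants: 12 hydroxy enone
Product: 13 aldehyde
Conditions: Dess–Martin periodinane, NaHCO3, CH2Cl2, 0 °C to rt
Reagents that add atoms: none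
Why: Dess–Martin oxidation of the primary alcohol under buffered, non-basic conditions, chosen so that the α-methine of the new aldehyde is not epimerised.

Step 10
Reactants: 14 3-methylfuran-2(5H)-one
Product: 15 tert-butyldimethyl[(3-methylfuran-2-yl)oxy]silane
Conditions: TBSOTf, Et3N, CH2Cl2, 0 °C
Reagents that add atoms: tert-butyldimethylsilyl trifluoromethanesulfonate, CC(C)(C)[Si](C)(C)OS(=O)(=O)C(F)(F)F
Why: O-Silylation of the butenolide through its dienolate (soft enolisation with silyl triflate and amine) gives the aromatic 2-silyloxyfuran.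

Step 11
Reactants: 13 aldehyde; 15 silyloxyfuran
Product: 16 hydroxyalkyl butenolide
Conditions: BF3·OEt2 (1.1 equiv), CH2Cl2, −78 °C; aqueous NaHCO3
Reagents that add atoms: none
Why: Vinylogous Mukaiyama aldol addition: the silyloxyfuran attacks the BF3-activated aldehyde through its C5, the aldehyde reacting far faster than the hindered enone at −78 °C; the two new stereocentres form as a mixture and both are removed in step 12.

Step 12
Reactants: 16 hydroxyalkyl butenolide
Product: 18 (Z)-ylidene butenolide enone, via mesylate 17 (not isolated)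
Conditions: MsCl, Et3N, CH2Cl2, −20 °C to rt
Reagents that add atoms: methanesulfonyl chloride, CS(=O)(=O)Cl (its atoms are carried only by 17)
Why: Mesylation and E1cB elimination through the furanolate should give the γ-ylidene butenolide with the (Z) geometry (alkyl group syn to the ring oxygen), the thermodynamically preferred and usual outcome of this dehydration.

Step 13
Reactants: 18 ylidene butenolide enone
Product: 19 (9S)-allylic alcohol
Conditions: (R)-2-methyl-CBS-oxazaborolidine (0.5 equiv), catecholborane, toluene, −78 °C
Reagents that add atoms: none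
Why: Corey–Bakshi–Shibata reduction, 1,2-selective for the enone and leaving the unsaturated lactone alone: with the α-methylvinyl arm as the large and the C10 methylene as the small group the (R)-catalyst should deliver hydride to the face that gives the 9S alcohol (catalyst control).

Step 14
Reactants: 19 allylic alcohol; 20 3-phenylpropanoyl chloride
Product: 21 target ester
Conditions: pyridine, DMAP (cat.), CH2Cl2, 0 °C to rt
Reagents that add atoms: none
Why: DMAP-catalysed acylation of the secondary allylic alcohol by the acid chloride, with retention at C9, gives the target.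

Compound list
1 | (4aS,7S,7aR)-4,7-dimethyl-5,6,7,7a-tetrahydrocyclopenta[c]pyran-1(4aH)-one (cis,trans-nepetalactone) | O=C1OC=C(C)[C@H]2CC[C@H](C)[C@@H]12 | starting material
2 | (4S,4aR,7S,7aR)-4,7-dimethylhexahydrocyclopenta[c]pyran-1(3H)-one (dihydronepetalactone) | O=C1OC[C@@H](C)[C@H]2CC[C@H](C)[C@@H]12 | intermediate
3 | tert-butyl bromoacetate | BrCC(=O)OC(C)(C)C | starting material
4 | tert-butyl 2-[(4S,4aR,7S,7aR)-4,7-dimethyl-1-oxohexahydrocyclopenta[c]pyran-7a(1H)-yl]acetate (cis-fused; acetate arm cis to the C7 methyl) | O=C1OC[C@@H](C)[C@H]2CC[C@H](C)[C@@]12CC(=O)OC(C)(C)C | intermediate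
5 | tert-butyl 2-[(4S,4aR,7S,7aR)-1-hydroxy-4,7-dimethylhexahydrocyclopenta[c]pyran-7a(1H)-yl]acetate (lactol, both anomers) | OC1OC[C@@H](C)[C@H]2CC[C@H](C)[C@@]12CC(=O)OC(C)(C)C | intermediate
6 | triphenylphosphine | c1ccc(cc1)P(c1ccccc1)c1ccccc1 | starting material
7 | 3-bromo-2-methylpropanoic acid (racemic) | CC(CBr)C(=O)O | starting material
8 | (2-carboxypropyl)triphenylphosphonium bromide | CC(C[P+](c1ccccc1)(c1ccccc1)c1ccccc1)C(=O)O.[Br-] | intermediate
9 | (3Z)-4-[(1S,2R,5S)-1-(2-tert-butoxy-2-oxoethyl)-2-[(2S)-1-hydroxypropan-2-yl]-5-methylcyclopentyl]-2-methylbut-3-enoic acid (both C2 epimers) | OC[C@@H](C)[C@H]1CC[C@H](C)[C@@]1(CC(=O)OC(C)(C)C)/C=C\C(C)C(=O)O | intermediate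
10 | methyl ester of 9 | OC[C@@H](C)[C@H]1CC[C@H](C)[C@@]1(CC(=O)OC(C)(C)C)/C=C\C(C)C(=O)OC | intermediate
11 | tert-butyl (1S,4R)-4-[(2S)-1-hydroxypropan-2-yl]-1,8-dimethyl-9-oxospiro[4.5]dec-6-ene-10-carboxylate (spiro centre as in 4; C8 and C10 as mixtures) | OC[C@@H](C)[C@H]1CC[C@H](C)[C@@]12C=CC(C)C(=O)C2C(=O)OC(C)(C)C | intermediate
12 | (1S,4R,5S)-4-[(2S)-1-hydroxypropan-2-yl]-1,8-dimethylspiro[4.5]dec-7-en-9-one | OC[C@@H](C)[C@H]1CC[C@H](C)[C@@]12CC=C(C)C(=O)C2 | intermediate
13 | (1S,4R,5S)-1,8-dimethyl-4-[(2S)-1-oxopropan-2-yl]spiro[4.5]dec-7-en-9-one | O=C[C@@H](C)[C@H]1CC[C@H](C)[C@@]12CC=C(C)C(=O)C2 | intermediate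
14 | 3-methylfuran-2(5H)-one | CC1=CCOC1=O | starting material
15 | tert-butyldimethyl[(3-methylfuran-2-yl)oxy]silane | Cc1ccoc1O[Si](C)(C)C(C)(C)C | intermediate
16 | (1S,4R,5S)-4-[(2S)-1-hydroxy-1-(4-methyl-5-oxo-2,5-dihydrofuran-2-yl)propan-2-yl]-1,8-dimethylspiro[4.5]dec-7-en-9-one (mixture at the carbinol and the furanone C2) | CC1=CC(OC1=O)C(O)[C@@H](C)[C@H]2CC[C@H](C)[C@@]23CC=C(C)C(=O)C3 | intermediate
17 | methanesulfonate of 16 | CC1=CC(OC1=O)C(OS(C)(=O)=O)[C@@H](C)[C@H]2CC[C@H](C)[C@@]23CC=C(C)C(=O)C3 | intermediate
18 | (1S,4R,5S)-1,8-dimethyl-4-[(1Z,2S)-1-(4-methyl-5-oxofuran-2(5H)-ylidene)propan-2-yl]spiro[4.5]dec-7-en-9-one | CC1=C/C(=C/[C@@H](C)[C@H]2CC[C@H](C)[C@@]23CC=C(C)C(=O)C3)OC1=O | intermediate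
19 | (5Z)-5-{(2S)-2-[(1S,4R,5S,9S)-9-hydroxy-1,8-dimethylspiro[4.5]dec-7-en-4-yl]propylidene}-3-methylfuran-2(5H)-one | CC1=C/C(=C/[C@@H](C)[C@H]2CC[C@H](C)[C@@]23CC=C(C)[C@@H](O)C3)OC1=O | intermediate
20 | 3-phenylpropanoyl chloride | O=C(Cl)CCc1ccccc1 | starting material
21 | (1S,4R,5S,9S)-1,8-dimethyl-4-[(1Z,2S)-1-(4-methyl-5-oxofuran-2(5H)-ylidene)propan-2-yl]spiro[4.5]dec-7-en-9-yl 3-phenylpropanoate | CC1=C/C(=C/[C@@H](C)[C@H]2CC[C@H](C)[C@@]23CC=C(C)[C@@H](OC(=O)CCc2ccccc2)C3)OC1=O | target

Total step count: 14. Longest linear sequence: 12 steps (steps 1–3, 5–9 and 11–14; steps 4 and 10 prepare the two reagents).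

Steps most likely to fail

Step 5. The β-carboxylate ylide may fragment to methacrylate and PPh3 before it adds to the hindered, neopentyl-type lactol, or the olefination may simply be too slow. The fallback sets out from 5 and comes back at 12. Wittig reaction of 5 with Ph3P=CHOMe (from (methoxymethyl)triphenylphosphonium chloride and KOt-Bu) should give the enol ether F1. Hydrolysis (aqueous HCl, THF) should give the one-carbon-homologated aldehyde F2. Still–Gennari olefination with ethyl 2-[bis(2,2,2-trifluoroethoxy)phosphoryl]propanoate (KN(SiMe3)2, 18-crown-6, THF, −78 °C) should give the (Z)-conjugated ethyl ester F3. The conditions of step 7 should close F3 to the conjugated β-keto ester F4, and the conditions of step 8 should convert F4 into 12.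

Step 7. The Claisen closure may run in the other direction, from the more acidic α-carbon of the unsaturated methyl ester; the open chain may stall as its (E)-conjugated isomer; or acyl transfer to the side-chain alkoxide may intervene. The fallback sets out from 2 and comes back at 12; it uses no activating group and closes the same bond by an organosamarium acyl substitution. Alkylation of the enolate of 2 with CH2I2 should give the iodomethyl lactone F5, and i-Bu2AlH the iodomethyl lactol F6. Wittig reaction with 8 should give the iodo hydroxy acid F7, and MeI/KHCO3 the iodo methyl ester F8. SmI2 with catalytic tris(dibenzoylmethanato)iron, Fe(dbm)3, in THF at −30 °C should then effect a Barbier-type intramolecular nucleophilic acyl substitution to the β,γ-unsaturated ketone F9, which DBU conjugates to 12.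

Step 13. Facial selectivity may be poor if the catalyst and the inherent bias of the spiro ring oppose each other, and a slow reduction could allow attack on the ylidene butenolide. The fallback sets out from 18 and comes back at 21. Substrate-controlled Luche reduction (NaBH4, CeCl3·7H2O, MeOH, −78 °C) is tried first. Should it deliver the C9 epimer F10, Mitsunobu esterification with 3-phenylpropanoic acid (PPh3, DIAD, THF, 0 °C) inverts C9 and gives 21 directly.

Further compounds
F1 | step 5 | tert-butyl 2-[2-[(2S)-1-hydroxypropan-2-yl]-1-(2-methoxyethenyl)-5-methylcyclopentyl]acetate (ring stereocentres as in 9, E/Z mixture) | OC[C@@H](C)[C@H]1CC[C@H](C)[C@@]1(CC(=O)OC(C)(C)C)C=COC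
F2 | step 5 | tert-butyl 2-[2-[(2S)-1-hydroxypropan-2-yl]-5-methyl-1-(2-oxoethyl)cyclopentyl]acetate (ring stereocentres as in 9) | OC[C@@H](C)[C@H]1CC[C@H](C)[C@@]1(CC(=O)OC(C)(C)C)CC=O
F3 | step 5 | ethyl (2Z)-4-[1-(2-tert-butoxy-2-oxoethyl)-2-[(2S)-1-hydroxypropan-2-yl]-5-methylcyclopentyl]-2-methylbut-2-enoate (ring stereocentres as in 9) | OC[C@@H](C)[C@H]1CC[C@H](C)[C@@]1(CC(=O)OC(C)(C)C)C/C=C(/C)C(=O)OCC
F4 | step 5 | tert-butyl 4-[(2S)-1-hydroxypropan-2-yl]-1,8-dimethyl-9-oxospiro[4.5]dec-7-ene-10-carboxylate (stereocentres as in 12, C10 mixture) | OC[C@@H](C)[C@H]1CC[C@H](C)[C@@]12CC=C(C)C(=O)C2C(=O)OC(C)(C)C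
F5 | step 7 | 7a-(iodomethyl)dihydronepetalactone (iodomethyl on the face taken by the acetate arm in 4) | O=C1OC[C@@H](C)[C@H]2CC[C@H](C)[C@@]12CI
F6 | step 7 | lactol of F5 (both anomers) | OC1OC[C@@H](C)[C@H]2CC[C@H](C)[C@@]12CI
F7 | step 7 | (3Z)-4-[2-[(2S)-1-hydroxypropan-2-yl]-1-(iodomethyl)-5-methylcyclopentyl]-2-methylbut-3-enoic acid (ring stereocentres as in 9) | OC[C@@H](C)[C@H]1CC[C@H](C)[C@@]1(CI)/C=C\C(C)C(=O)O
F8 | step 7 | methyl ester of F7 | OC[C@@H](C)[C@H]1CC[C@H](C)[C@@]1(CI)/C=C\C(C)C(=O)OC
F9 | step 7 | 4-[(2S)-1-hydroxypropan-2-yl]-1,8-dimethylspiro[4.5]dec-6-en-9-one (β,γ-unsaturated isomer of 12, C8 mixture) | OC[C@@H](C)[C@H]1CC[C@H](C)[C@@]12C=CC(C)C(=O)C2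
F10 | step 13 | (9R)-epimer of 19 | CC1=C/C(=C/[C@@H](C)[C@H]2CC[C@H](C)[C@@]23CC=C(C)[C@H](O)C3)OC1=O
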